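Each half is a 2,3-seco ent-labdane: a cyclohexane (ring B) fused to a tetrahydropyran (ring C). Everything rests on cutting C5–C10 in ring B: C10, which carries CH3 and CH2CO2H, is the β-carbon of a (Z)-3-methyl enoate on C9, and C5 is a radical beside the isobutyrate carbon C4. Ring C is built first, with C8, C9, C13 and C14 fixed by two Sharpless epoxidations. One 6-exo radical cyclization then closes ring B and sets the quaternary C10 and C5 by relay from C9 and C8. The bicyclic diester diol is split into both halves, which are joined by acylation and unmasked.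

Key step: step 14

Remark: labdane numbering is used (ring B = C5–C10; ring C = O, C8, C9, C11, C12, C13; C2 and C3 are the carboxyl carbons; primes mark the hydroxylated half). Compounds 19 and 20 are carried as C5 epimers, because C5 becomes a radical in step 14.

Step 1
Reactants: 1 nerol
Product: 2 neryl tert-butyldimethylsilyl ether
Conditions: TBSCl, imidazole, DMF, 0 °C → rt
Reagents that add atoms: tert-butyldimethylsilyl chloride, CC(C)(C)[Si](C)(C)Cl
Why: Routine silylation masks the C15 hydroxyl through the organometallic steps and forms no stereocenter.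

Step 2
Reactants: 2 neryl tert-butyldimethylsilyl ether
Product: 3 (2E,6Z)-8-silyloxy-2,6-dimethylocta-2,6-dien-1-ol (C7 allylic alcohol)
Conditions: SeO2 (cat.), t-BuOOH, salicylic acid (cat.), CH2Cl2, rt
Reagents that add atoms: tert-butyl hydroperoxide, CC(C)(C)OO
Why: Riley allylic oxidation should attack the (E)-methyl of the more electron-rich terminal alkene, while the C13=C14 alkene is deactivated by its allylic silyloxy group.

Step 3
Reactants: 3 C7 allylic alcohol
Product: 4 (8S,9S)-8,9-epoxy alcohol
Conditions: Ti(OiPr)4 (cat.), L-(+)-diethyl tartrate (cat.), t-BuOOH, 4 Å MS, CH2Cl2, −20 °C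
Reagents that add atoms: tert-butyl hydroperoxide, CC(C)(C)OO
Why: Sharpless asymmetric epoxidation of the (E)-2-methyl allylic alcohol sets C8 and C9 under reagent control, and the silyl-protected allylic alkene is not a substrate.

Step 4
Reactants: 4 (8S,9S)-8,9-epoxy alcohol; 5 trimethylsilylacetylene
Product: 6 (8R,9S)-9-(trimethylsilylethynyl) 7,8-diol
Conditions: 5, n-BuLi, toluene, 0 °C; Et2AlCl; then 4, 0 °C → rt
Reagents that add atoms: none
Why: Alkynylalane opening of the 2,3-epoxy alcohol should occur at C9, directed by the aluminium alkoxide and blocked at quaternary C8, with inversion, which fixes the C8/C9 relationship that becomes the trans ring fusion.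

Step 5
Reactants: 6 (8R,9S)-alkynyl 7,8-diol
Product: 8 (8R,9S)-7,8-epoxide, via primary tosylate 7 (not isolated)
Conditions: NaH, N-tosylimidazole, THF, 0 °C → rt
Reagents that add atoms: none
Why: Sulfonylation of the primary alkoxide and Williamson closure by the tertiary alkoxide give the 2,2-disubstituted epoxide without breaking the C8–O bond.

Step 6
Reactants: 8 (8R,9S)-7,8-epoxide
Product: 9 (8S,9S)-8-(but-3-enyl) tertiary alcohol
Conditions: CH2=CHCH2MgBr, CuI (cat.), THF, −30 → 0 °C
Reagents that add atoms: allylmagnesium bromide, C=CC[Mg]Br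
Why: Copper-catalysed Grignard opening at the CH2 terminus adds C6 and C5 as a butenyl chain and returns the free C8 hydroxyl, with the silyl-capped alkyne inert.

Step 7
Reactants: 9 (8S,9S)-butenyl tertiary alcohol
Product: 10 (8S,9S)-enyne diol with free C15 allylic alcohol
Conditions: Bu4NF, THF, rt
Reagents that add atoms: none
Why: Fluoride cleaves both the silyl ether and the alkynylsilane and so frees the allylic alcohol for the second epoxidation.

Step 8
Reactants: 10 (8S,9S)-enyne diol
Product: 12 ring C diol (8S,9S,13R,14R), via epoxy diol 11 (not isolated)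
Conditions: Ti(OiPr)4 (cat.), D-(−)-diethyl tartrate (cat.), t-BuOOH, 4 Å MS, CH2Cl2, −20 °C; then camphorsulfonic acid (cat.), 0 °C → rt
Reagents that add atoms: tert-butyl hydroperoxide, CC(C)(C)OO
Why: Sharpless epoxidation of the (Z)-allylic alcohol sets C13 and C14 under reagent control, and acid then triggers 6-exo-tet opening at the tertiary epoxide carbon C13 by the C8 hydroxyl with inversion, which closes ring C.

Step 9
Reactants: 12 ring C diol
Product: 13 ring C 14,15-acetonide
Conditions: Me2C(OMe)2, PPTS (cat.), CH2Cl2, rt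
Reagents that add atoms: 2,2-dimethoxypropane, COC(C)(C)OC
Why: Acetonide formation on the terminal 1,2-diol removes the acidic protons before the acetylide chemistry.

Step 10
Reactants: 13 ring C 14,15-acetonide
Product: 15 2-(trimethylsilyl)ethyl ynoate, via lithium acetylide 14 (not isolated)
Conditions: n-BuLi, THF, −78 °C; ClCO2CH2CH2SiMe3, −78 → 0 °C
Reagents that add atoms: 2-(trimethylsilyl)ethyl chloroformate, C[Si](C)(C)CCOC(=O)Cl
Why: Deprotonation of the terminal alkyne and C-acylation by the chloroformate bring in C2 as a fluoride-labile ester.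

Step 11
Reactants: 15 2-(trimethylsilyl)ethyl ynoate
Product: 16 (Z)-3-methyl enoate (ester cis to C9)
Conditions: Me2CuLi, THF, −78 °C; NH4Cl (aq), −78 °C
Reagents that add atoms: lithium dimethylcuprate, [Li+].C[Cu-]C
Why: Syn-carbocupration of the ynoate and cold protonation should place the new methyl (C20) cis to H-1, so that the ester is cis to C9.

Step 12
Reactants: 16 (Z)-3-methyl enoate
Product: 17 C5 aldehyde
Conditions: OsO4 (cat.), NaIO4, 2,6-lutidine, dioxane/H2O, rt
Reagents that add atoms: osmium tetroxide, O=[Os](=O)(=O)=O; sodium periodate, [Na+].[O-]I(=O)(=O)=O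
Why: Lemieux–Johnson cleavage of the monosubstituted alkene is much faster than attack on the electron-poor trisubstituted enoate.

Step 13
Reactants: 17 C5 aldehyde; 18 allyl isobutyrate
Product: 20 C5 O-phenyl thionocarbonate, via lithium aldolate 19 (not isolated)
Conditions: 18, LiN(iPr)2, THF, −78 °C; then 17; then PhOC(S)Cl (excess), −78 → −20 °C
Reagents that add atoms: O-phenyl chlorothionoformate, S=C(Cl)Oc1ccccc1
Why: Aldol addition of the ester enolate forms the C4–C5 bond and the quaternary C4, and the lithium aldolate is thioacylated cold before it can undergo retro-aldol cleavage.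

Step 14
Reactants: 20 C5 O-phenyl thionocarbonate
Product: 21 bicyclic diester acetonide (5S,8S,9S,10R,13R,14R)
Conditions: (Me3Si)3SiH, AIBN (slow addition), toluene (2 mM), 100 °C
Reagents that add atoms: none
Why: The silyl radical adds to the thiocarbonyl sulfur and β-scission releases a secondary C5 radical (Barton–McCombie generation), which adds to C10, the β-carbon of the enoate, after which the α-ester radical at C1 takes hydrogen from the silane; the closest known reaction type is the hydride-mediated Giese radical cyclization onto acrylates. Ring B is closed through its C5–C10 bond in the 6-exo-trig mode, and because C7 and C10 are already trans on ring C the new ring fusion can only be trans. C10 is controlled by allylic 1,3-strain: the ester cis to C9 holds H-9 in the enoate plane, so the radical tethered through C8 can reach only the face that leaves CH3-20 anti to H-9 and CH2CO2R equatorial. C5 is controlled by the chair transition state, in which the bulky CMe2CO2allyl group sits equatorial and H-5 ends axial, cis to H-9. The step needs 6-exo attack at C10 to outrun reduction of the open-chain radical and 1,5-hydrogen transfer; the polarity match of a nucleophilic alkyl radical with the enoate β-carbon, the slow hydrogen donor and its slow addition at high dilution are meant to secure this.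

Step 15
Reactants: 21 bicyclic diester acetonide
Product: 22 bicyclic diester 14,15-diol
Conditions: AcOH/THF/H2O, 40 °C
Reagents that add atoms: none
Why: Mild aqueous acid hydrolyses the dioxolane and should leave both esters and the tertiary ether untouched.

Step 16
Reactants: 22 bicyclic diester 14,15-diol
Product: 23 14-ene (vinyl) diester
Conditions: PPh3, I2, imidazole, toluene, 110 °C
Reagents that add atoms: none
Why: Garegg–Samuelsson deoxygenation converts the terminal vicinal diol through iodophosphonium intermediates into the C14=C15 alkene without touching C13.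

Step 17
Reactants: 23 14-ene diester
Product: 24 14-ene C3 acid
Conditions: Pd(PPh3)4 (cat.), morpholine, THF, rt
Reagents that add atoms: none
Why: Tsuji–Trost deallylation frees the hindered C3 acid while the silylethyl ester and the vinyl group remain.

Step 18
Reactants: 24 14-ene C3 acid; 22 bicyclic diester 14,15-diol
Product: 26 protected dimer ester, via acid chloride 25 (not isolated)
Conditions: 24, 1-chloro-N,N,2-trimethylprop-1-en-1-amine, CH2Cl2, 0 °C → rt; then 22, pyridine, DMAP, CH2Cl2, 0 → 40 °C
Reagents that add atoms: none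
Why: The neutral chloroenamine gives the pivaloyl-like acid chloride, which under DMAP catalysis should acylate only the primary C15' hydroxyl, because the C14' hydroxyl next to quaternary C13' is too hindered.

Step 19
Reactants: 26 protected dimer ester
Product: 27 dimer C3' acid
Conditions: Pd(PPh3)4 (cat.), morpholine, THF, rt
Reagents that add atoms: none
Why: A second Tsuji–Trost deallylation liberates the C3' acid without hydrolytic conditions that could endanger the inter-unit ester.

Step 20
Reactants: 27 dimer C3' acid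
Product: 28 Excoecarin R1
Conditions: Bu4NF, THF, 0 °C → rt; pH 4 buffer work-up
Reagents that add atoms: none
Why: Fluoride attacks silicon and both 2-(trimethylsilyl)ethyl esters fragment to carboxylate, ethylene and Me3SiF, a non-hydrolytic unmasking that leaves the hindered inter-unit ester and all stereocenters intact.

Compound list
1 | nerol | CC(C)=CCC/C(C)=C\CO | starting material
2 | neryl tert-butyldimethylsilyl ether | CC(C)=CCC/C(C)=C\CO[Si](C)(C)C(C)(C)C | intermediate
3 | (2E,6Z)-8-silyloxy-2,6-dimethylocta-2,6-dien-1-ol (C7 allylic alcohol) | OC/C(C)=C/CC/C(C)=C\CO[Si](C)(C)C(C)(C)C | intermediate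
4 | (8S,9S)-8,9-epoxy alcohol | OC[C@]1(C)O[C@H]1CC/C(C)=C\CO[Si](C)(C)C(C)(C)C | intermediate
5 | trimethylsilylacetylene | C#C[Si](C)(C)C | starting material
6 | (8R,9S)-9-(trimethylsilylethynyl) 7,8-diol | OC[C@](C)(O)[C@H](C#C[Si](C)(C)C)CC/C(C)=C\CO[Si](C)(C)C(C)(C)C | intermediate
7 | primary (C7) tosylate of 6 | Cc1ccc(cc1)S(=O)(=O)OC[C@](C)(O)[C@H](C#C[Si](C)(C)C)CC/C(C)=C\CO[Si](C)(C)C(C)(C)C | intermediate
8 | (8R,9S)-7,8-epoxide | C[Si](C)(C)C#C[C@H](CC/C(C)=C\CO[Si](C)(C)C(C)(C)C)[C@]1(C)CO1 | intermediate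
9 | (8S,9S)-8-(but-3-enyl) tertiary alcohol | C[Si](C)(C)C#C[C@H](CC/C(C)=C\CO[Si](C)(C)C(C)(C)C)[C@@](C)(O)CCC=C | intermediate
10 | (8S,9S)-enyne diol (free C15 allylic alcohol, terminal alkyne) | C#C[C@H](CC/C(C)=C\CO)[C@@](C)(O)CCC=C | intermediate
11 | (8S,9S,13S,14R)-13,14-epoxy diol | OC[C@H]1O[C@@]1(C)CC[C@@H](C#C)[C@](C)(CCC=C)O | intermediate
12 | ring C diol (8S,9S,13R,14R): 2,2,6,6-tetrasubstituted tetrahydropyran with 9-ethynyl, 8-butenyl and 13-(1,2-dihydroxyethyl) | OC[C@@H](O)[C@@]1(C)CC[C@@H](C#C)[C@](C)(CCC=C)O1 | intermediate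
13 | ring C 14,15-acetonide | CC1(C)OC[C@@H](O1)[C@@]2(C)CC[C@@H](C#C)[C@](C)(CCC=C)O2 | intermediate
14 | lithium acetylide of 13 | CC1(C)OC[C@@H](O1)[C@@]2(C)CC[C@@H](C#C[Li])[C@](C)(CCC=C)O2 | intermediate
15 | 2-(trimethylsilyl)ethyl ynoate | CC1(C)OC[C@@H](O1)[C@@]2(C)CC[C@@H](C#CC(=O)OCC[Si](C)(C)C)[C@](C)(CCC=C)O2 | intermediate
16 | (Z)-3-methyl enoate (ester cis to C9) | CC1(C)OC[C@@H](O1)[C@@]2(C)CC[C@@H](/C(C)=C\C(=O)OCC[Si](C)(C)C)[C@](C)(CCC=C)O2 | intermediate
17 | C5 aldehyde | CC1(C)OC[C@@H](O1)[C@@]2(C)CC[C@@H](/C(C)=C\C(=O)OCC[Si](C)(C)C)[C@](C)(CCC=O)O2 | intermediate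
18 | allyl isobutyrate | CC(C)C(=O)OCC=C | starting material
19 | lithium aldolate (C5 epimers) | CC1(C)OC[C@@H](O1)[C@@]2(C)CC[C@@H](/C(C)=C\C(=O)OCC[Si](C)(C)C)[C@](C)(CCC(O[Li])C(C)(C)C(=O)OCC=C)O2 | intermediate
20 | C5 O-phenyl thionocarbonate (C5 epimers) | CC1(C)OC[C@@H](O1)[C@@]2(C)CC[C@@H](/C(C)=C\C(=O)OCC[Si](C)(C)C)[C@](C)(CCC(OC(=S)Oc3ccccc3)C(C)(C)C(=O)OCC=C)O2 | intermediate
21 | bicyclic diester acetonide (5S,8S,9S,10R,13R,14R; C2 silylethyl ester, C3 allyl ester) | CC1(C)OC[C@@H](O1)[C@@]2(C)CC[C@H]3[C@](C)(CC(=O)OCC[Si](C)(C)C)[C@@H](C(C)(C)C(=O)OCC=C)CC[C@]3(C)O2 | intermediate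
22 | bicyclic diester 14,15-diol | OC[C@@H](O)[C@@]1(C)CC[C@H]2[C@](C)(CC(=O)OCC[Si](C)(C)C)[C@@H](C(C)(C)C(=O)OCC=C)CC[C@]2(C)O1 | intermediate
23 | 14-ene (vinyl) diester | C=C[C@@]1(C)CC[C@H]2[C@](C)(CC(=O)OCC[Si](C)(C)C)[C@@H](C(C)(C)C(=O)OCC=C)CC[C@]2(C)O1 | intermediate
24 | 14-ene C3 acid (C2 silylethyl ester) | C=C[C@@]1(C)CC[C@H]2[C@](C)(CC(=O)OCC[Si](C)(C)C)[C@@H](C(C)(C)C(=O)O)CC[C@]2(C)O1 | intermediate
25 | C3 acid chloride of 24 | C=C[C@@]1(C)CC[C@H]2[C@](C)(CC(=O)OCC[Si](C)(C)C)[C@@H](C(C)(C)C(=O)Cl)CC[C@]2(C)O1 | intermediate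
26 | protected dimer ester (C3–O–C15' link; C2 and C2' silylethyl esters, C3' allyl ester) | C=C[C@@]1(C)CC[C@H]2[C@](C)(CC(=O)OCC[Si](C)(C)C)[C@@H](C(C)(C)C(=O)OC[C@@H](O)[C@@]3(C)CC[C@H]4[C@](C)(CC(=O)OCC[Si](C)(C)C)[C@@H](C(C)(C)C(=O)OCC=C)CC[C@]4(C)O3)CC[C@]2(C)O1 | intermediate
27 | dimer C3' acid (C2 and C2' silylethyl esters) | C=C[C@@]1(C)CC[C@H]2[C@](C)(CC(=O)OCC[Si](C)(C)C)[C@@H](C(C)(C)C(=O)OC[C@@H](O)[C@@]3(C)CC[C@H]4[C@](C)(CC(=O)OCC[Si](C)(C)C)[C@@H](C(C)(C)C(=O)O)CC[C@]4(C)O3)CC[C@]2(C)O1 | intermediate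
28 | Excoecarin R1 | C=C[C@@]1(C)CC[C@H]2[C@](C)(CC(=O)O)[C@@H](C(C)(C)C(=O)OC[C@@H](O)[C@@]3(C)CC[C@H]4[C@](C)(CC(=O)O)[C@@H](C(C)(C)C(=O)O)CC[C@]4(C)O3)CC[C@]2(C)O1 | target

Total step count: 20. Longest linear sequence: 20 steps (1 → 28; the coupling partner 22 lies on the same line as acid 24).

Steps most likely to fail

Step 14 is the riskiest. The C5 radical may be reduced before it cyclizes, or may take the allylic hydrogen from C9 by 1,5-transfer. The bond forms between two heavily substituted carbons, and ring C must adopt the conformer with C7 and C10 both equatorial, which may slow closure and erode facial selectivity at C10. The fallback sets out from aldehyde 17 and returns at 21. The aldol with the lithium enolate of 18 is worked up to give the β-hydroxy ester F1. Oxidation with the triacetoxyperiodinane DMP gives the β-keto ester F2. SmI2 in THF with t-BuOH at −78 °C should form the ketyl, which adds 6-exo to C10 under the same allylic-strain control and gives the C5 tertiary alcohol F3. Acylation with methyl chlorooxoacetate, pyridine and DMAP gives the methyl oxalate F4. Bu3SnH with AIBN in toluene at 110 °C then removes the oxygen, and the tertiary C5 radical should take hydrogen on the face opposite the axial C20 methyl to give 21.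

Step 18 may suffer from sluggish acylation by the neopentyl-type acid chloride, competing acylation of the C14' hydroxyl, or acyl migration. The fallback sets out from diol 22 and acid 24 and returns at 26. NaH and N-tosylimidazole convert 22 through its primary tosylate F5 into the (14R)-14,15-epoxide F6, with C14 retained. The caesium carboxylate of 24 (Cs2CO3, DMF, 70 °C) then opens F6 at the primary C15' to give 26 directly, since carboxylate alkylation is far less sensitive to hindrance at the acid.

Step 16 may stall at an iodide at the hindered C14 without elimination, or be diverted by participation of the ring oxygen. The fallback sets out from 22 and returns at 23. NaIO4 in THF/H2O cleaves the diol to the non-enolisable C14 aldehyde F7, and Wittig methylenation with Ph3P=CH2 (from Ph3PCH3Br and KN(SiMe3)2, THF, 0 °C) rebuilds the vinyl group of 23.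

Further compounds
F1 | step 14 | β-hydroxy ester from 17 and 18 (C5 epimers) | CC1(C)OC[C@@H](O1)[C@@]2(C)CC[C@@H](/C(C)=C\C(=O)OCC[Si](C)(C)C)[C@](C)(CCC(O)C(C)(C)C(=O)OCC=C)O2
F2 | step 14 | C5 β-keto ester | CC1(C)OC[C@@H](O1)[C@@]2(C)CC[C@@H](/C(C)=C\C(=O)OCC[Si](C)(C)C)[C@](C)(CCC(=O)C(C)(C)C(=O)OCC=C)O2
F3 | step 14 | bicyclic C5 tertiary alcohol (either C5 epimer) | CC1(C)OC[C@@H](O1)[C@@]2(C)CC[C@H]3[C@](C)(CC(=O)OCC[Si](C)(C)C)C(O)(C(C)(C)C(=O)OCC=C)CC[C@]3(C)O2
F4 | step 14 | methyl oxalate of F3 | CC1(C)OC[C@@H](O1)[C@@]2(C)CC[C@H]3[C@](C)(CC(=O)OCC[Si](C)(C)C)C(OC(=O)C(=O)OC)(C(C)(C)C(=O)OCC=C)CC[C@]3(C)O2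
F5 | step 18 | primary (C15) tosylate of 22 | Cc1ccc(cc1)S(=O)(=O)OC[C@@H](O)[C@@]2(C)CC[C@H]3[C@](C)(CC(=O)OCC[Si](C)(C)C)[C@@H](C(C)(C)C(=O)OCC=C)CC[C@]3(C)O2
F6 | step 18 | (14R)-14,15-epoxide of the bicyclic diester | C1O[C@H]1[C@@]2(C)CC[C@H]3[C@](C)(CC(=O)OCC[Si](C)(C)C)[C@@H](C(C)(C)C(=O)OCC=C)CC[C@]3(C)O2
F7 | step 16 | C14 aldehyde (15-nor) of the bicyclic diester | O=C[C@@]1(C)CC[C@H]2[C@](C)(CC(=O)OCC[Si](C)(C)C)[C@@H](C(C)(C)C(=O)OCC=C)CC[C@]2(C)O1
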